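## Analysis of the target

The target 34 (CNP0324515.1) is the methyl ester of a C25 acid built on a trans-fused labdane decalin (ring A: C1–C5 and C10; ring B: C5–C10). C9 carries a chain C11–C16 that ends in a 4-methylbutenolide (C16 is C5 of the furan-2(5H)-one), C17 is the methyl on C8, C18 the ester carbon on C4, C19 and C20 the methyls on C4 and C10. Six of the eight stereocentres sit on the decalin: C4 (β-methyl, α-CO2Me), C5 (α-H), C10 (β-methyl), C6 (α-OH, equatorial, peri to the equatorial ester), C8 (α-OH, β-methyl, so that C17 and C20 are 1,3-diaxial) and C9 (β-chain, equatorial). The remaining two, C14 (S, a secondary allylic hydroperoxide beside the 13-methylene) and C16 (S, the γ-carbon of the butenolide), are 1,3-anti and too far from the ring to be controlled by it. The hydroperoxide is sensitive to reduction, base (Kornblum–DeLaMare fragmentation, addition to the butenolide), acid (Hock cleavage) and transition metals. The butenolide is sensitive to base (γ-deprotonation at C16, conjugate addition), the tertiary C8 carbinol dehydrates or closes onto any activated C12, and the 6α-OH/C18 ester pair can lactonise. The difficulties are an oxygen on the unactivated methylene C6, the hindered fully substituted C8 next to C9, two chain stereocentres without relay, and a peroxide that must be introduced last. The strategy rests on two features: the vicinal trans pair C8 (tertiary carbinol, O on the α face, methyl C17) and C9 (methine bearing C11) on ring B is what a ketyl leaves when it adds to the β-carbon of an enoate, and ring A with its C4 carboxyl is ring A of dehydroabietic acid (1).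

## Retrosynthetic reasoning

**C14–O bond.** The hydroperoxide of 34 is disconnected first, because it survives almost no reagent. It is traced to the acid-labile peroxyketal 33, which also still carries the 6-O-silyl group, and 33 to the (14R)-allylic alcohol 31 through its mesylate 32. Cutting the C–O bond (and not building the peroxide by an ene reaction on an olefin) makes C14 a carbinol whose configuration can be set by a reagent and then inverted in an SN2 step with a peroxy anion. The forward step has to favour direct substitution over allylic transposition and must spare the butenolide.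

**C14 carbinol.** Alcohol 31 is taken back to the α-methylene ketone 30. The ring is too remote to bias C14, so a catalyst-controlled carbonyl reduction is the reliable way to set it. Keeping C14 as a ketone up to this point also activates the chain fragment for the preceding radical coupling.

**C11–C12 bond.** Enone 30 is cut between C11 and C12. On the ring side this leaves a primary C11 radical, available by loss of CO2 from the carboxylate 29, which is the opened form of lactone 15. On the chain side it leaves the allyl sulfone 26, whose methylene terminus becomes C12 and whose sulfonylmethyl carbon becomes the 13-methylene. This cut is chosen because C12 of the ring fragment is already a carboxyl carbon after the key step, so no redox adjustment is needed. A radical at C11 also tolerates the free tertiary 8α-hydroxyl, which would close to a tetrahydrofuran or a lactone with any electrophilic or activated C12. The whole C12–C16 unit with the butenolide arrives in one convergent step.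

**C6–O bond.** The silyl ether 15 and the hydroxy ester 14 lead back to the bislactone 13 and this to the lactone acid 12. C6 is an unactivated methylene, and the only functional group within reach is the equatorial C18 carboxyl, peri to 6α-H. Using it as an internal director turns the ester carbon that the resin acid supplies into the tool for the C–H oxidation. The temporary 18,6α-lactone is then opened by methanol to give back exactly the ester and the alcohol of the target. The 12,8α-lactone is closed beforehand so that the tertiary alcohol and C12 are masked and electron-poor during the oxidation.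

**Lactone acid.** Compound 12 comes from the hydroxy diester 10 by cleavage of both methyl esters and closure of the γ-lactone. The C18 methyl ester therefore serves only as a protecting group through the first half of the route.

**C8–C9 bond (key disconnection).** Diester 10 is opened between C8 and C9 to the keto enoate 9. No other ring B bond is as productive: this cut removes the ring, the tertiary carbinol and the C9 stereocentre together. It leaves a methyl ketone and an enoate that are both easy to make, and it keeps C4, C5 and C10 on an intact cyclohexane that anchors the transition state. The forward reaction must join an electrophilic ketone carbon to an electrophilic enoate β-carbon, which calls for a reductive ketyl closure with divalent samarium.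

**Precursor.** Enoate 9 is cut at C9=C11 into the keto aldehyde 7 and the phosphonate 8. Compound 7 is reached from the seco diacid 3 by differentiating its two carboxyl groups through 4, 5 and 6: the unhindered C8 acid becomes the methyl ketone, the neopentyl C9 acid the aldehyde. Diacid 3 results from excision of the aromatic ring of 2, the methyl ester of 1, so that C8 and C9 are the two former arene carbons bearing sp3 substituents.

**Chain fragment and peroxide reagent.** Sulfone 26 is traced through 25, 24 and 23 to the butenolide 22 (allylic chlorination, sulfinate substitution, oxidation). Butenolide 22 opens at its ring C=C to the acrylate 21 of alcohol 20, whose C16 centre comes from a catalyst-controlled reduction of ketone 19. The carbon chain of 19 is cut at C14–C15 into 16 and 17 (aldol to 18), and the carbinol formed there need not be controlled because it ends as the C14 ketone. The peroxy nucleophile 28 is made from 27.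

## Alternatives that were turned down

**Alternative 1:** The bond cut is C18–O, with the carbon skeleton taken from a 4,4-dimethyl labdane lactone. The 6α-hydroxy 12,8α-lactone A1 would be converted into its hypoiodite with a hypervalent iodine oxidant and iodine under visible light. The 6α-alkoxy radical abstracts hydrogen from the equatorial 4α-methyl by 1,5-transfer, and iodination and ring closure give the 6α,18-ether A2. In its favour, this alkoxy-radical functionalisation is among the most dependable remote C–H reactions, the peri geometry is ideal, and ring B with its 8α-oxygen could be bought in the chiral pool, so no arene excision and no ring closure would be needed. On reliability of the C–H step it is stronger than the chosen route. Against it, A1 needs the 6α-hydroxyl to be there already, and nothing in a 4,4-dimethyl lactone directs an oxidant to C6. Further, A2 holds C18 two oxidation levels too low, so an ether-to-lactone oxidation next to the tertiary C6–H and a methanolysis have to follow before the material would reach the stage of 13. β-Scission of the alkoxy radical towards the tertiary C5 radical is a competing path. The chosen strategy offers in exchange a C18 that is at the carboxyl level from the first step and serves as the director itself, so one C–H oxidation suffices.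

**Alternative 2:** Both rings are cut at once, at C3–C4 and C5–C10. The dithiane-masked trienone A3 would undergo an intramolecular Diels–Alder reaction, thermally or with an aluminium Lewis acid, to the trans-fused 6-oxo-octalin A4. In its favour, it is convergent, the C6 oxygen is present from the start as the ketone, C8 is masked at the carbonyl level and C9 already bears a three-carbon handle. On C6 it is stronger than the chosen route, which needs a C–H oxidation. Against it, both new bonds end at quaternary carbons (C4 and C10) flanking C5. The dienophile is trisubstituted with geminal methyl and ester, and the diene terminus carries a cis methyl that disfavours the s-cis conformer, so reactivity and endo/exo control are doubtful. Four stereocentres depend on two alkene geometries and on a C9 centre that must first be made enantiopure. After the cycloaddition A4 still needs hydrogenation of C1=C2, a thermodynamic reduction to the equatorial 6α-alcohol (hydride from the open α face gives the axial epimer), and introduction of C17 from the hindered β face of C8, where nucleophiles prefer the α face. The chosen strategy takes C4, C5 and C10 in the correct absolute configuration from 1 and sets C8 and C9 in one step with the oxygen on the required face.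

**Alternative 3:** The strategic bond is C6–O. The lactone acid A5 would be oxidised with an iron–PDP catalyst and hydrogen peroxide at the 6α C–H bond to the bislactone A6. A5 and A6 are the same compounds as 12 and 13, and the chosen route uses this reaction as step 10, so on this point the two are equally strong. As a strategy, however, it leaves open where A5 comes from. The lactone acid with a 4α-carboxyl is not a chiral-pool compound, so ring B, the C8 carbinol and the C8–C9 bond would still have to be made, or C18 oxidised up from a methyl group. It would also make the least predictable step of the synthesis the pivot (a strained, doubly trans-fused lactone, and possible over-oxidation at C6). The chosen strategy supplies A5 (as 12) in nine steps from 1. It also keeps the C6 oxidation exchangeable: an amide-based radical lactonisation can replace it without touching the key disconnection.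

Key step: step 8

## Route

Remark: α/β and the locants C1–C20 follow the labdane numbering defined in the analysis, also for the ring-opened compounds 3–9; side-chain carbons are C11–C16 counted from C9.
Assumption: technical dehydroabietic acid (1) is used after purification to the single enantiomer (recrystallisation of its 2-aminoethanol salt).

Step 1
Reactants: 1 dehydroabietic acid
Product: 2 methyl dehydroabietate
Conditions: MeI, K2CO3, DMF, rt
Reagents that add atoms: iodomethane, CI
Why: SN2 alkylation of the carboxylate at oxygen (Williamson-type esterification) bypasses the hindered neopentyl carbonyl; no stereocentre is touched.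

Step 2
Reactants: 2 methyl dehydroabietate
Product: 3 seco diacid (C8 and C9 carboxylic acids; C18 methyl ester)
Conditions: RuCl3·xH2O (5 mol %), NaIO4 (excess), CCl4–MeCN–H2O, rt
Reagents that add atoms: sodium periodate, [Na+].[O-]I(=O)(=O)=O; water, O
Why: RuO4 (octavalent ruthenium) formed in situ degrades the trialkylbenzene ring (oxidative arene degradation); C8 and C9, which carry the sp3 substituents C7 and C10, remain as carboxyl carbons, while C11–C14 and the isopropyl group leave as CO2 and isobutyric acid. C4, C5 and C10 have no enolisable hydrogen next to a carbonyl group and keep their configuration.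

Step 3
Reactants: 3 seco diacid
Product: 4 C8 Weinreb amide with free C9 acid
Conditions: 1,1'-carbonyldiimidazole (1.05 equiv), CH2Cl2, 0 °C; then MeNHOMe·HCl, rt
Reagents that add atoms: N,O-dimethylhydroxylamine hydrochloride, CNOC.Cl
Why: Acyl imidazole formation and aminolysis (amide coupling) are far faster at the unhindered primary C8 carboxyl than at the C9 carboxyl on quaternary C10; a mixed anhydride between the two acids would be opened by the amine at the same, less hindered carbonyl.

Step 4
Reactants: 4 C8 Weinreb amide with free C9 acid
Product: 5 C8 methyl ketone with free C9 acid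
Conditions: MeMgBr (3 equiv), THF, −20 → 0 °C; aq. NH4Cl
Reagents that add atoms: methylmagnesium bromide, C[Mg]Br
Why: Grignard addition to a Weinreb amide stops at the chelated tetrahedral adduct, which releases the ketone only on work-up; the first equivalent is spent on the acid, whose salt is inert, and the neopentyl ester does not react at this temperature.

Step 5
Reactants: 5 C8 methyl ketone with free C9 acid
Product: 6 diol (C8 carbinol as epimer mixture; C9 primary alcohol)
Conditions: BH3·SMe2, THF, 0 °C → rt; MeOH
Reagents that add atoms: none
Why: Borane reduces the carboxylic acid (through the acyloxyborane) and the ketone but not the hindered ester; the carbinol centre at C8 forms unselectively, which is immaterial because it is oxidised in step 6.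

Step 6
Reactants: 6 diol
Product: 7 keto aldehyde (C8 methyl ketone; C9 aldehyde)
Conditions: Dess–Martin periodinane, NaHCO3, CH2Cl2, rt
Reagents that add atoms: none
Why: Dess–Martin oxidation of both alcohols under buffered, non-enolising conditions; the aldehyde on quaternary C10 has no α-hydrogen and the keto aldehyde sees no base, so no aldol closure is expected.

Step 7
Reactants: 7 keto aldehyde; 8 trimethyl phosphonoacetate
Product: 9 ring A keto enoate (C8 methyl ketone; (E)-C9=C11 enoate; C18 methyl ester)
Conditions: NaH (1.0 equiv), 8 (1.05 equiv), THF, 0 °C → rt
Reagents that add atoms: none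
Why: Horner–Wadsworth–Emmons olefination; the stabilised phosphonate anion is too weakly basic to enolise the methyl ketone and reacts with the aldehyde much faster than with the ketone, and the bulky aldehyde gives the (E)-enoate.

Step 8
Reactants: 9 ring A keto enoate
Product: 10 8α-hydroxy decalin diester (C12 and C18 methyl esters)
Conditions: SmI2 (2.5 equiv), HMPA, t-BuOH (2 equiv), THF, −78 → −20 °C
Reagents that add atoms: none
Why: Electron transfer from divalent samarium to the C8 ketone gives a samarium ketyl that adds to C9, the β-carbon of the enoate, and a second electron and a proton from t-BuOH turn the resulting ester enolate radical into the C11 methylene; the closest known reaction type is the SmI2-mediated reductive cyclisation of ketones onto α,β-unsaturated esters. Ring B (C5–C10) closes in the 6-exo-trig mode with C9=C11 exocyclic. C9 is set by the chair that ring A enforces: C5–C6 and C10–C9 are both equatorial on ring A, so the strain-free chair places C9=C11 pseudo-equatorial and H9 anti to the axial C20 methyl, which gives the 9β chain. C8 is set by the ketyl substituents: the oxygen with its HMPA-solvated trivalent samarium is the larger group and repels the enoate dipole, so it takes the pseudo-equatorial position and leaves C17 axial, which is the 8α-O/9β-C11 trans arrangement. The step needs this trans selectivity although it brings C17 syn-axial to C20; the early transition state with a long C8···C9 distance and the size of the solvated O–Sm group are what should secure it. It also needs ketyl addition to outrun plain saturation of the enoate, which the intramolecular 6-exo geometry and the low temperature favour. Partial closure of the samarium alkoxide onto C12 would be harmless, because step 9 converges on 12.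

Step 9
Reactants: 10 8α-hydroxy decalin diester
Product: 12 lactone acid (C12→O8 γ-lactone; free C18 carboxyl), via 8α-hydroxy diacid 11 (not isolated)
Conditions: NaSEt, DMF, 90 °C; then 2 M HCl, THF, 40 °C
Reagents that add atoms: none
Why: Thiolate attacks the O-methyl carbons (SN2 dealkylation), so both esters are cleaved irrespective of the hindrance at C18; on acidification the γ-hydroxy acid closes to the unstrained trans-fused γ-lactone and leaves the C18 carboxyl free.

Step 10
Reactants: 12 lactone acid
Product: 13 bislactone (C12→O8 and C18→O6α)
Conditions: [Fe(PDP)(MeCN)2](SbF6)2 (3 × 5 mol %, the antipode matched to 12), H2O2 (50 % aq., 3 × 1.2 equiv), MeCN, rt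
Reagents that add atoms: hydrogen peroxide, OO (oxygen source where hydroxylation precedes ring closure; otherwise the ring oxygen is that of the carboxyl group)
Why: Carboxylic-acid-directed C–H lactonisation with a non-haem iron catalyst: the C18 carboxylate binds iron in place of the usual acetic acid additive, and the iron-oxo unit reaches only the γ-hydrogen 6α-H, which lies peri to the equatorial carboxyl; C–O bond formation occurs with retention, so the oxygen is 6α. The ring A methylenes are out of reach of the bound oxidant, and the tertiary C5–H and C9–H bonds are deactivated by the neighbouring carboxyl and lactone groups.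

Step 11
Reactants: 13 bislactone
Product: 14 6α-hydroxy lactone ester
Conditions: K2CO3 (0.3 equiv), MeOH, 0 °C → rt; aq. NH4Cl
Reagents that add atoms: methanol, CO
Why: Base-catalysed transesterification; the doubly trans-fused 18,6α-lactone is the strained one and opens to the methyl ester, whereas the unstrained 12,8α-lactone on the tertiary carbinol is retained or re-forms on work-up (any 8-hydroxy 12-methyl ester would converge in step 22).

Step 12
Reactants: 14 6α-hydroxy lactone ester
Product: 15 6α-triethylsilyloxy lactone ester
Conditions: TESOTf, 2,6-lutidine, CH2Cl2, −40 °C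
Reagents that add atoms: triethylsilyl triflate, CC[Si](CC)(CC)OS(=O)(=O)C(F)(F)F
Why: Silyl triflate silylation of the hindered equatorial secondary alcohol; the ether blocks acyl transfer from C18 to O6 under the basic conditions of step 22 and sulfonylation in step 24.

Step 13
Reactants: 16 3-methylbut-3-en-2-one; 17 methacrolein
Product: 18 (±)-5-hydroxy-2,6-dimethylhepta-1,6-dien-3-one
Conditions: LiN(i-Pr)2 (LDA), THF, −78 °C; then 17; aq. NH4Cl
Reagents that add atoms: none
Why: Aldol addition of the kinetic lithium enolate (deprotonation at the methyl group of the enone) to the aldehyde carbonyl; the carbinol centre (C14 of the target) is racemic, which is immaterial because it is oxidised in step 20.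

Step 14
Reactants: 18 (±)-5-hydroxy-2,6-dimethylhepta-1,6-dien-3-one
Product: 19 (±)-2,6-dimethyl-5-(triethylsilyloxy)hepta-1,6-dien-3-one
Conditions: TESCl, imidazole, DMF, 0 °C
Reagents that add atoms: chlorotriethylsilane, CC[Si](Cl)(CC)CC
Why: Standard silylation; the ether prevents hydroxyl-directed hydride delivery in step 15 and survives steps 16–19.

Step 15
Reactants: 19 (±)-2,6-dimethyl-5-(triethylsilyloxy)hepta-1,6-dien-3-one
Product: 20 (3S,5RS)-2,6-dimethyl-5-(triethylsilyloxy)hepta-1,6-dien-3-ol
Conditions: (R)-2-methyl-CBS-oxazaborolidine (20 mol %), catecholborane, toluene, −78 °C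
Reagents that add atoms: none
Why: Corey–Bakshi–Shibata reduction; the isopropenyl group acts as the large and the methylene as the small substituent, so the (R)-oxazaborolidine should give the (S)-carbinol (C16 of the target) in both C5 epimers, and catecholborane at low temperature does not hydroborate the alkenes.

Step 16
Reactants: 20 (3S,5RS)-2,6-dimethyl-5-(triethylsilyloxy)hepta-1,6-dien-3-ol
Product: 21 acrylate of 20
Conditions: acryloyl chloride, i-Pr2NEt, DMAP (cat.), CH2Cl2, −20 → 0 °C
Reagents that add atoms: acryloyl chloride, C=CC(=O)Cl
Why: O-Acylation of the secondary allylic alcohol, with retention at the carbinol carbon.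

Step 17
Reactants: 21 acrylate of 20
Product: 22 (5S)-4-methyl-5-[3-methyl-2-(triethylsilyloxy)but-3-enyl]furan-2(5H)-one
Conditions: second-generation Hoveyda–Grubbs catalyst (5 mol %), toluene (5 mM), 80 °C
Reagents that add atoms: none
Why: Ring-closing metathesis between the acrylate and the neighbouring 1,1-disubstituted alkene closes the five-membered butenolide; closure onto the distal isopropenyl group would give a seven-membered ring and is slower. C16 is not touched.

Step 18
Reactants: 22 (5S)-4-methyl-5-[3-methyl-2-(triethylsilyloxy)but-3-enyl]furan-2(5H)-one
Product: 23 (5S)-5-[3-(chloromethyl)-2-(triethylsilyloxy)but-3-enyl]-4-methylfuran-2(5H)-one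
Conditions: N-chlorosuccinimide, PhSeCl (10 mol %), CH2Cl2, rt
Reagents that add atoms: N-chlorosuccinimide, O=C1CCC(=O)N1Cl
Why: Selenium-catalysed ene-type allylic chlorination of the remaining electron-rich 1,1-disubstituted alkene: chlorine enters at the terminal carbon and the double bond moves to the former methyl group; the electron-poor butenolide alkene does not react.

Step 19
Reactants: 23 (5S)-5-[3-(chloromethyl)-2-(triethylsilyloxy)but-3-enyl]-4-methylfuran-2(5H)-one
Product: 24 (5S)-4-methyl-5-[3-(phenylsulfonylmethyl)-2-(triethylsilyloxy)but-3-enyl]furan-2(5H)-one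
Conditions: PhSO2Na, n-Bu4NI (cat.), DMF, rt
Reagents that add atoms: sodium benzenesulfinate, [Na+].[O-]S(=O)c1ccccc1
Why: S-Alkylation of the sulfinate by the allylic chloride (SN2; the SN2′ path gives the same constitution).

Step 20
Reactants: 24 (5S)-4-methyl-5-[3-(phenylsulfonylmethyl)-2-(triethylsilyloxy)but-3-enyl]furan-2(5H)-one
Product: 26 (5S)-4-methyl-5-[2-oxo-3-(phenylsulfonylmethyl)but-3-enyl]furan-2(5H)-one, via allylic carbinol 25 (not isolated)
Conditions: CrO3, H2SO4, acetone–H2O, 0 °C
Reagents that add atoms: none
Why: Jones oxidation; the aqueous acid cleaves the triethylsilyl ether and hexavalent chromium oxidises the liberated allylic alcohol, which merges the two carbinol epimers into one enone. The acidic medium avoids β-elimination of the lactone oxygen from the β-acyloxy ketone.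

Step 21
Reactants: 27 2,3-dimethylbut-2-ene
Product: 28 2-methoxypropan-2-yl hydroperoxide
Conditions: O3, MeOH–CH2Cl2, −78 °C
Reagents that add atoms: ozone, [O-][O+]=O; methanol, CO
Why: Ozonolysis of the tetrasubstituted alkene in methanol; the carbonyl oxide is trapped by the solvent as the α-methoxy hydroperoxide, a hydroperoxide-anion equivalent whose ketal is later removed by mild acid.

Step 22
Reactants: 15 6α-triethylsilyloxy lactone ester; 26 (5S)-4-methyl-5-[2-oxo-3-(phenylsulfonylmethyl)but-3-enyl]furan-2(5H)-one
Product: 30 coupled C14 enone (13-methylene-14-oxo chain on C9), via cesium carboxylate 29 (not isolated)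
Conditions: CsOH·H2O (1.05 equiv), THF–MeOH–H2O, 40 °C, evaporate; then 26 (1.5 equiv), 9-mesityl-3,6-di-tert-butyl-10-phenylacridinium tetrafluoroborate (5 mol %), MeCN–H2O (9:1), 450 nm LEDs, rt
Reagents that add atoms: cesium hydroxide monohydrate, O.[OH-].[Cs+] (its atoms are in intermediate 29 only)
Why: Hydroxide opens the unhindered lactone carbonyl and spares the neopentyl ester; the excited acridinium oxidises the carboxylate, CO2 is lost, and the primary C11 radical adds to the methylene terminus of the ketone-activated allyl sulfone, after which β-scission of the sulfonyl radical (or reduction and sulfinate loss) gives the C11–C12 bond (photoredox decarboxylative allylation, a radical addition–fragmentation). The carboxyl group is never activated, so the free 8α-hydroxyl cannot re-lactonise, and no stereocentre is involved.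

Step 23
Reactants: 30 coupled C14 enone
Product: 31 (14R)-allylic alcohol
Conditions: (S)-2-methyl-CBS-oxazaborolidine (0.5 equiv), catecholborane (3 equiv), toluene–CH2Cl2, −78 °C
Reagents that add atoms: none
Why: Corey–Bakshi–Shibata reduction of the α-methylene ketone; the alkenyl carbon C13 is the large and the C15 methylene the small substituent, so the (S)-oxazaborolidine should give the (14R)-alcohol under reagent control, independent of the remote centres, and 1,2-reduction is favoured at −78 °C.

Step 24
Reactants: 31 (14R)-allylic alcohol; 28 2-methoxypropan-2-yl hydroperoxide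
Product: 33 (14S)-peroxyketal, via (14R)-mesylate 32 (not isolated)
Conditions: Ms2O, i-Pr2NEt, CH2Cl2, −40 °C; then 28, CsOH·H2O, DMF, −20 → 0 °C
Reagents that add atoms: methanesulfonic anhydride, CS(=O)(=O)OS(C)(=O)=O (in intermediate 32 only)
Why: Sulfonylation of the only unhindered free hydroxyl (the tertiary 8α-OH is much slower at −40 °C), then SN2 displacement by the weakly basic, strongly nucleophilic peroxy anion, the known route from secondary sulfonates to hydroperoxides with inversion; (14R) becomes (14S).

Step 25
Reactants: 33 (14S)-peroxyketal
Product: 34 CNP0324515.1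
Conditions: AcOH–THF–H2O (3:1:1), rt
Reagents that add atoms: none
Why: Mild acid hydrolysis cleaves the peroxyketal (to acetone and methanol) and the triethylsilyl ether; hydroperoxide, butenolide, tertiary alcohol and esters should tolerate aqueous acetic acid.

## Compound list

1 | dehydroabietic acid (abieta-8,11,13-trien-18-oic acid) | CC(C)c1ccc2c(c1)CC[C@@H]1[C@]2(C)CCC[C@@]1(C)C(=O)O | starting material
2 | methyl dehydroabietate | CC(C)c1ccc2c(c1)CC[C@@H]1[C@]2(C)CCC[C@@]1(C)C(=O)OC | intermediate
3 | seco diacid: 2-(2-carboxyethyl)-3-(methoxycarbonyl)-1,3-dimethylcyclohexane-1-carboxylic acid, C4/C5/C10 as in 1 (4α-CO2Me, 4β-Me, 5α-H, 10β-Me) | OC(=O)[C@@]1(C)CCC[C@@](C)(C(=O)OC)[C@@H]1CCC(=O)O | intermediate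
4 | C8 N-methoxy-N-methylamide of 3 with free C9 acid | OC(=O)[C@@]1(C)CCC[C@@](C)(C(=O)OC)[C@@H]1CCC(=O)N(C)OC | intermediate
5 | keto acid: C5 chain CH2CH2C(=O)CH3 (C8 methyl ketone), C9 acid on C10 | OC(=O)[C@@]1(C)CCC[C@@](C)(C(=O)OC)[C@@H]1CCC(C)=O | intermediate
6 | diol: C9 hydroxymethyl on C10, C8 secondary alcohol (both C8 epimers) | OC[C@@]1(C)CCC[C@@](C)(C(=O)OC)[C@@H]1CCC(C)O | intermediate
7 | keto aldehyde: C9 formyl on C10, C8 methyl ketone | O=C[C@@]1(C)CCC[C@@](C)(C(=O)OC)[C@@H]1CCC(C)=O | intermediate
8 | trimethyl phosphonoacetate | COC(=O)CP(=O)(OC)OC | starting material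
9 | ring A keto enoate: (E)-C9=C11 methyl enoate on C10, C8 methyl ketone, C18 methyl ester | COC(=O)/C=C/[C@@]1(C)CCC[C@@](C)(C(=O)OC)[C@@H]1CCC(C)=O | intermediate
10 | dimethyl 8α-hydroxy-13,14,15,16-tetranorlabdane-12,18-dioate (5α-H, 9α-H, 8β-Me, 10β-Me, 4α-CO2Me) | COC(=O)C[C@@H]1[C@@]2(C)CCC[C@@](C)(C(=O)OC)[C@@H]2CC[C@@]1(C)O | intermediate
11 | 8α-hydroxy-13,14,15,16-tetranorlabdane-12,18-dioic acid | OC(=O)C[C@@H]1[C@@]2(C)CCC[C@@](C)(C(=O)O)[C@@H]2CC[C@@]1(C)O | intermediate (not isolated)
12 | lactone acid: 12,8α-olide of 11 with free C18 carboxyl | O=C1C[C@@H]2[C@@]3(C)CCC[C@@](C)(C(=O)O)[C@@H]3CC[C@@]2(C)O1 | intermediate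
13 | bislactone: 12,8α-olide and 18,6α-olide | O=C1C[C@@H]2[C@@]3(C)CCC[C@@](C)(C(=O)O4)[C@@H]3[C@@H]4C[C@@]2(C)O1 | intermediate
14 | methyl 6α-hydroxy-12,8α-olide-18-oate | O=C1C[C@@H]2[C@@]3(C)CCC[C@@](C)(C(=O)OC)[C@@H]3[C@@H](O)C[C@@]2(C)O1 | intermediate
15 | 6α-triethylsilyl ether of 14 | O=C1C[C@@H]2[C@@]3(C)CCC[C@@](C)(C(=O)OC)[C@@H]3[C@@H](O[Si](CC)(CC)CC)C[C@@]2(C)O1 | intermediate
16 | 3-methylbut-3-en-2-one | CC(=O)C(C)=C | starting material
17 | methacrolein | C=C(C)C=O | starting material
18 | (±)-5-hydroxy-2,6-dimethylhepta-1,6-dien-3-one | C=C(C)C(O)CC(=O)C(C)=C | intermediate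
19 | (±)-2,6-dimethyl-5-(triethylsilyloxy)hepta-1,6-dien-3-one | C=C(C)C(O[Si](CC)(CC)CC)CC(=O)C(C)=C | intermediate
20 | (3S,5RS)-2,6-dimethyl-5-(triethylsilyloxy)hepta-1,6-dien-3-ol | C=C(C)[C@@H](O)CC(O[Si](CC)(CC)CC)C(C)=C | intermediate
21 | (3S,5RS)-2,6-dimethyl-5-(triethylsilyloxy)hepta-1,6-dien-3-yl acrylate | C=CC(=O)O[C@@H](CC(O[Si](CC)(CC)CC)C(C)=C)C(C)=C | intermediate
22 | (5S)-4-methyl-5-[3-methyl-2-(triethylsilyloxy)but-3-enyl]furan-2(5H)-one (both silyloxy epimers) | C=C(C)C(O[Si](CC)(CC)CC)C[C@@H]1OC(=O)C=C1C | intermediate
23 | (5S)-5-[3-(chloromethyl)-2-(triethylsilyloxy)but-3-enyl]-4-methylfuran-2(5H)-one | C=C(CCl)C(O[Si](CC)(CC)CC)C[C@@H]1OC(=O)C=C1C | intermediate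
24 | (5S)-4-methyl-5-[3-(phenylsulfonylmethyl)-2-(triethylsilyloxy)but-3-enyl]furan-2(5H)-one | C=C(CS(=O)(=O)c1ccccc1)C(O[Si](CC)(CC)CC)C[C@@H]1OC(=O)C=C1C | intermediate
25 | (5S)-5-[2-hydroxy-3-(phenylsulfonylmethyl)but-3-enyl]-4-methylfuran-2(5H)-one | C=C(CS(=O)(=O)c1ccccc1)C(O)C[C@@H]1OC(=O)C=C1C | intermediate (not isolated)
26 | (5S)-4-methyl-5-[2-oxo-3-(phenylsulfonylmethyl)but-3-enyl]furan-2(5H)-one | C=C(CS(=O)(=O)c1ccccc1)C(=O)C[C@@H]1OC(=O)C=C1C | intermediate
27 | 2,3-dimethylbut-2-ene | CC(C)=C(C)C | starting material
28 | 2-methoxypropan-2-yl hydroperoxide | COC(C)(C)OO | intermediate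
29 | cesium 8α-hydroxy-18-methoxy-18-oxo-6α-(triethylsilyloxy)-13,14,15,16-tetranorlabdan-12-oate | [Cs+].[O-]C(=O)C[C@@H]1[C@@]2(C)CCC[C@@](C)(C(=O)OC)[C@@H]2[C@@H](O[Si](CC)(CC)CC)C[C@@]1(C)O | intermediate (not isolated)
30 | coupled enone: C9–CH2CH2–C(=CH2)–C(=O)–CH2–[(S)-butenolide], 6α-OTES, 8α-OH, C18 methyl ester | C=C(CC[C@@H]1[C@@]2(C)CCC[C@@](C)(C(=O)OC)[C@@H]2[C@@H](O[Si](CC)(CC)CC)C[C@@]1(C)O)C(=O)C[C@@H]1OC(=O)C=C1C | intermediate
31 | (14R)-allylic alcohol of 30 | C=C(CC[C@@H]1[C@@]2(C)CCC[C@@](C)(C(=O)OC)[C@@H]2[C@@H](O[Si](CC)(CC)CC)C[C@@]1(C)O)[C@@H](C[C@@H]1OC(=O)C=C1C)O | intermediate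
32 | (14R)-methanesulfonate of 31 | C=C(CC[C@@H]1[C@@]2(C)CCC[C@@](C)(C(=O)OC)[C@@H]2[C@@H](O[Si](CC)(CC)CC)C[C@@]1(C)O)[C@@H](C[C@@H]1OC(=O)C=C1C)OS(C)(=O)=O | intermediate (not isolated)
33 | (14S)-(2-methoxypropan-2-yl)peroxy compound, 6α-OTES | C=C(CC[C@@H]1[C@@]2(C)CCC[C@@](C)(C(=O)OC)[C@@H]2[C@@H](O[Si](CC)(CC)CC)C[C@@]1(C)O)[C@H](C[C@@H]1OC(=O)C=C1C)OOC(C)(C)OC | intermediate
34 | CNP0324515.1: 4α-CO2Me, 6α,8α-diol, (14S)-hydroperoxide, 13-methylene, (16S)-4-methylbutenolide | C=C(CC[C@@H]1[C@@]2(C)CCC[C@@](C)(C(=O)OC)[C@@H]2[C@@H](O)C[C@@]1(C)O)[C@H](C[C@@H]1OC(=O)C=C1C)OO | target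

## Step count and least certain steps

Total step count: 25 (steps 1–12 ring part, 13–20 chain fragment, 21 peroxide reagent, 22–25 union and end game). Longest linear sequence: 16 steps (steps 1–12 and 22–25, from 1).

**Step 8 (key step).** Electron transfer to the enoate may compete with ketyl formation, which would saturate C9=C11 without ring closure; HMPA accelerates both processes. Facial control at C8 may also erode, because the axial C17 must pass the C20 methyl in the transition state. Fallback: from 9, the ring is closed as a neutral chain reaction through the O-stannyl ketyl (n-Bu3SnH added slowly, AIBN, benzene, 80 °C). No free electrons are present to reduce the enoate, the tin ketyl adds to the same carbon, and hydrogen transfer from the stannane followed by hydrolytic work-up returns to the route at 10. No new compound is made.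

**Step 10.** Non-directed oxidation at the ring A methylenes may compete with the directed path. If hydroxylation precedes a slow closure of the strained, doubly trans-fused lactone, the C6 carbinol may be oxidised on to the ketone. The catalyst antipode may also matter (matched and mismatched pairing). Fallback: from 12, the acid is converted ((COCl)2, cat. DMF; NH3) into the primary amide F1. Its N-iodoamide, generated and photolysed in one flask (PhI(OAc)2, I2, visible light, CH2Cl2), gives an amidyl radical that takes the 6α-hydrogen by 1,5-transfer in a Hofmann–Löffler–Freytag-type process. Iodination at C6 and ring closure through the amide oxygen give the iminolactone F2, which is hydrolysed on aqueous work-up and returns to the route at 13.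

**Step 22.** Photo-oxidation of the unactivated primary carboxylate may be slow, so that reduction of the radical to the C11–H compound gains ground. The carboxylate may be O-allylated by addition–elimination on 26 in the dark, and the lactone oxygen may be lost from the β-acyloxy ketone by β-elimination in the mildly basic medium. Fallback: from 29, silylation (TMSCl, imidazole, DMF; buffered work-up) gives the 8-O-trimethylsilyl acid F3. Esterification with N-hydroxyphthalimide (DIC, DMAP cat.) gives the redox-active ester F4. Reductive fragmentation ([Ru(bpy)3](PF6)2, Hantzsch ester, i-Pr2NEt, blue light) in the presence of 26 gives the silylated enone F5, and brief treatment with AcOH in MeOH removes the trimethylsilyl group and returns to the route at 30. This route generates the same radical without a nucleophilic carboxylate.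

**Step 24.** The peroxy anion may attack the 13-methylene carbon (allylic transposition), the secondary allylic mesylate may ionise with loss of configuration at C14, elimination to the diene may occur, and the peroxy anion may add to the butenolide. Fallback: from 31, Mitsunobu displacement with 2-nitrobenzenesulfonylhydrazide (PPh3, DEAD, THF, −30 °C → rt) gives the adduct F6. On warming it loses sulfinic acid and dinitrogen with transposition of the double bond to the 13(14)-olefin F7. The Schenck ene reaction of F7 (O2, tetraphenylporphyrin, visible light, CH2Cl2, 0 °C) gives the silylated hydroperoxide F8. It would have to be separated from its C14 epimer and from regioisomers by HPLC, and this lower selectivity is the price of neutral, orthogonal conditions. Desilylation (AcOH–THF–H2O) returns to the route at 34.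

**Step 2.** Benzylic oxidation at C7 to the aryl ketone may precede ring cleavage; the ketone deactivates the arene and the degradation stalls. Fallback: the ring is made electron-rich first. From 2, Friedel–Crafts acetylation (AcCl, AlCl3) gives the 12-acetyl compound F9, Baeyer–Villiger oxidation (mCPBA) the aryl acetate F10 and methanolysis (K2CO3, MeOH) the phenol F11. The phenol is degraded by RuCl3/NaIO4 under milder conditions and returns to the route at 3.

## Further compounds

F0 | step 8 | none | none
F1 | step 10 | primary C18 carboxamide of the 12,8α-lactone | O=C1C[C@@H]2[C@@]3(C)CCC[C@@](C)(C(N)=O)[C@@H]3CC[C@@]2(C)O1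
F2 | step 10 | 18,6α-iminolactone of the 12,8α-lactone | O=C1C[C@@H]2[C@@]3(C)CCC[C@@](C)(C(=N)O4)[C@@H]3[C@@H]4C[C@@]2(C)O1
F3 | step 22 | 6α-triethylsilyloxy-8α-trimethylsilyloxy C12 acid, C18 methyl ester | OC(=O)C[C@@H]1[C@@]2(C)CCC[C@@](C)(C(=O)OC)[C@@H]2[C@@H](O[Si](CC)(CC)CC)C[C@@]1(C)O[Si](C)(C)C
F4 | step 22 | N-hydroxyphthalimide ester of F3 | O=C(C[C@@H]1[C@@]2(C)CCC[C@@](C)(C(=O)OC)[C@@H]2[C@@H](O[Si](CC)(CC)CC)C[C@@]1(C)O[Si](C)(C)C)ON1C(=O)c2ccccc2C1=O
F5 | step 22 | 8-O-trimethylsilyl ether of 30 | C=C(CC[C@@H]1[C@@]2(C)CCC[C@@](C)(C(=O)OC)[C@@H]2[C@@H](O[Si](CC)(CC)CC)C[C@@]1(C)O[Si](C)(C)C)C(=O)C[C@@H]1OC(=O)C=C1C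
F6 | step 24 | (14S)-N-amino-N-(2-nitrophenylsulfonyl)amine from 31 | C=C(CC[C@@H]1[C@@]2(C)CCC[C@@](C)(C(=O)OC)[C@@H]2[C@@H](O[Si](CC)(CC)CC)C[C@@]1(C)O)[C@H](C[C@@H]1OC(=O)C=C1C)N(N)S(=O)(=O)c1ccccc1[N+](=O)[O-]
F7 | step 24 | (13E)-13(14)-olefin with C13 methyl, 6α-OTES | C/C(CC[C@@H]1[C@@]2(C)CCC[C@@](C)(C(=O)OC)[C@@H]2[C@@H](O[Si](CC)(CC)CC)C[C@@]1(C)O)=C\C[C@@H]1OC(=O)C=C1C
F8 | step 24 | 6-O-triethylsilyl ether of 34 | C=C(CC[C@@H]1[C@@]2(C)CCC[C@@](C)(C(=O)OC)[C@@H]2[C@@H](O[Si](CC)(CC)CC)C[C@@]1(C)O)[C@H](C[C@@H]1OC(=O)C=C1C)OO
F9 | step 2 | methyl 12-acetyldehydroabietate | CC(C)c1c(C(C)=O)cc2c(c1)CC[C@@H]1[C@]2(C)CCC[C@@]1(C)C(=O)OC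
F10 | step 2 | methyl 12-acetoxydehydroabietate | CC(C)c1c(OC(C)=O)cc2c(c1)CC[C@@H]1[C@]2(C)CCC[C@@]1(C)C(=O)OC
F11 | step 2 | methyl 12-hydroxydehydroabietate | CC(C)c1c(O)cc2c(c1)CC[C@@H]1[C@]2(C)CCC[C@@]1(C)C(=O)OC
A1 | alternative 1 | 6α-hydroxy-13,14,15,16-tetranorlabdan-12,8α-olide (4,4-dimethyl) | O=C1C[C@@H]2[C@@]3(C)CCCC(C)(C)[C@@H]3[C@@H](O)C[C@@]2(C)O1
A2 | alternative 1 | 6α,18-epoxy-13,14,15,16-tetranorlabdan-12,8α-olide | O=C1C[C@@H]2[C@@]3(C)CCC[C@@](C)(CO4)[C@@H]3[C@@H]4C[C@@]2(C)O1
A3 | alternative 2 | dithiane-masked trienone: methyl (E)-2-methyl-4-oxobut-2-enoate unit joined through CH2 to a 1,3-dithiane carbon that bears the allyl- and (E)-2-methylbuta-1,3-dienyl-substituted C9 | C=CC[C@H](/C(C)=C/C=C)C1(CC(=O)/C=C(\C)C(=O)OC)SCCCS1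
A4 | alternative 2 | trans-fused 6-oxo-octalin ester with C8 dithiane and C9 allyl | C=CC[C@@H]1[C@@]2(C)C=CC[C@@](C)(C(=O)OC)[C@@H]2C(=O)CC13SCCCS3
A5 | alternative 3 | 12,8α-lactone C18 acid (same compound as 12) | O=C1C[C@@H]2[C@@]3(C)CCC[C@@](C)(C(=O)O)[C@@H]3CC[C@@]2(C)O1
A6 | alternative 3 | 18,6α:12,8α-bislactone (same compound as 13) | O=C1C[C@@H]2[C@@]3(C)CCC[C@@](C)(C(=O)O4)[C@@H]3[C@@H]4C[C@@]2(C)O1
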